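1. A small charge ran far: Saturday's flask, 4.3 mM of substrate at 35 °C, stood at 92.0 % product after 4.00 min. Friday's flask, a larger charge of 71 mM at 50 °C, stood at 14.9 % after 120 s.

all flasks: free catalyst 10 µM
- Saturday's: substrate 4.3 mM; coupling partner 22 mM; temperature 35 °C; run made earlier
- Friday's: substrate 71 mM; coupling partner 22 mM; temperature 50 °C; run made earlier
- spring: substrate 80 mM; coupling partner 22.0 mM; temperature 50 °C; time 2.5 min
- dawn: substrate 60 mM; coupling partner 22.0 mM; temperature 50 °C; time 2.5 min
- midnight: substrate 5.0 mM; coupling partner 22.0 mM; temperature 50 °C; time 2.5 min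
- summer: substrate 20 mM; coupling partner 22.0 mM; temperature 50 °C; time 2.5 min

- Saturday's (time / min: product / %, substrate / %): 0.667: 23.0, 77.7; 1.33: 43.2, 57.1; 2.00: 61.5, 39.0; 3.00: 81.1, 19.2; 4.00: 92.0, 7.3
- Friday's (time / s: product / %, substrate / %): 10.0: 1.2, 99.7; 25.0: 3.7, 96.1; 50.0: 7.6, 92.3; 80.0: 11.6, 89.8; 120: 14.9, 84.7

(readings scatter by 0.5 percentage points)

1. ranking by amount of product, in percent of the substrate charged, from high to low, at 2.5 min (spring / dawn / midnight / summer)
2. the amount of product, in percent of the substrate charged of the flask you put first, at 2.5 min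
3. the amount of product, in percent of the substrate charged of the flask you put last, at 2.5 min

2. In Friday's flask the product slope fell from 6.65 mM min⁻¹ (second to third reading) to 3.51 mM min⁻¹ (last two readings). Substrate still stood at 84.7 %, but, counting one coupling partner per product, about half of the coupling partner was used. With 22 mM charged, it is the limiting reagent there. So I froze substrate out of the reckoning.

3. First way: I extended the last slope to 2.5 min, which gave 12.3 mM. I called this Q, the substrate-rich yield: the millimolar product that a flask rich in substrate holds at that time, whatever its substrate charge, with Friday's coupling partner, catalyst and temperature.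

4. Second way: I let coupling partner decay at first order, with k = 0.302 min⁻¹, the early slope over the charge. This gave 11.7 mM, which parts from Q by 0.600 mM.

5. To find which way cheats, I tried the second on Friday's last reading; Q passes through that reading by construction, so this tests the second way and not Q. It gave 9.98 mM against 10.6 mM read, so it ran low by 0.85 percentage points of the charge, where a reading scatters by 0.5 points. On that modest evidence I kept Q.

6. Q gave me 15.4 % for spring, 20.5 % for dawn and, if summer stayed rich in substrate, 61.7 % for summer. Midnight's 5.0 mM lies under Q, and at the early slope it needs 0.752 min, so I expected it nearly finished.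

7. The forecast: midnight > summer > dawn > spring, top 98 %, low 15 %, a little under my spring figure. Its ground for the large flasks was the same freeze: “whatever the charge”.

8. The flasks gave midnight > summer > dawn > spring, with top 96.9 % and low 16.1 %.

    substrate + free catalyst → catalyst intermediate A (k = 3400 M⁻¹ s⁻¹, Ea = 28.0 kJ mol⁻¹)
    coupling partner + catalyst intermediate A ⇌ catalyst intermediate B (K = 80.0 M⁻¹, k = 2800 M⁻¹ s⁻¹, Ea = 37.0 kJ mol⁻¹, ΔH = −5.00 kJ mol⁻¹)
    catalyst intermediate B → catalyst intermediate C (k = 27.0 s⁻¹, Ea = 66.0 kJ mol⁻¹)
    catalyst intermediate C ⇌ by-product + catalyst intermediate D (K = 0.0260 M, k = 79.0 s⁻¹, Ea = 63.0 kJ mol⁻¹, ΔH = 36.0 kJ mol⁻¹)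
    catalyst intermediate D → free catalyst + product (k = 180 s⁻¹, Ea = 62.0 kJ mol⁻¹)
    (constants at 50 °C)

9. The ranking matched the forecast, and both values fell inside its ranges. Spring held 12.9 mM of product and dawn 12.7 mM, so 80 mM and 60 mM of substrate gave nearly one amount, 0.520 mM above Q for spring. Spring still had 84 % of its substrate and 42 % of its coupling partner. The neighbour is spring's flask with 20 mM of substrate. There, at 1.10 equiv of coupling partner to substrate, Q gives 61.7 %, and that flask gave 57.3 %.

All runs stem from a simulated flask with constants of no real substance, and the scatter is random.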